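## Structural features

The target is an octaphenol built on a 2,3,5,6-tetrahydrobenzo[1,2-b:5,4-b']difuran: the central benzene (ring B) carries O1 and O7 on the two carbons that flank C8–H, is fused to the dihydrofurans O1–C2–C3–C3a–C8a and O7–C6–C5–C4a–C7a, and bears a one-carbon branch (Cα, a CH2) on C4, the carbon between C3a and C4a. C2 and C6 each carry a 4-hydroxyphenyl ring (rings A and A'), C3 carries a free 3,5-dihydroxyphenyl ring (ring D), and the matching resorcinol ring on C5 (ring C) is tied through its ortho carbon to Cβ, a CH that bears the 2,4-dihydroxyphenyl ring E and is bonded to Cα, so that C4, C4a, C5, two carbons of ring C, Cβ and Cα make up a seven-membered carbocycle. There are five stereocentres, all R: the vicinal pairs C2/C3 and C5/C6, each trans across its dihydrofuran, and Cβ, which is 1,4-related to C5 across ring C and holds ring E on the same face of the seven-membered ring as H-5. The fragile parts are the eight electron-rich phenols (oxidation), the benzylic ether bonds O1–C2 and O7–C6, which ionise in acid because each carbon carries a para-oxygenated aryl group, and the doubly benzylic hydrogens at C3, C5 and Cβ. The real difficulty lies in the pentasubstituted ring B, where C3a, C4 and C4a carry three contiguous carbon branches, and in setting four stereocentres in one absolute sense on a framework whose only polar handles are the two ring oxygens. The key step exploits a hidden symmetry: once the bond between Cβ and ring C is cut, rings C and D become identical and the units O1–C2–C3 and O7–C6–C5 are related by a C2 axis through C4 and C8, each unit being the sum of a ring B phenol oxygen, its ortho benzylic carbon (C3 or C5, the exocyclic carbon of an o-quinone methide) and one added carbon (C2 or C6). Because O1 and O7 are meta to one another, ring B has no Kekulé structure that holds both quinone methides at once, so the two annulations must take place one after the other on the same arene.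

## Logic of the disconnections

**31 ⇒ 30.** The eight phenolic O–CH3 bonds are the last to be cleaved. Methyl is the one ether that survives organolithium, carbonate and trifluoroacetic acid, and boron trichloride cleaves it only where a neighbouring carbonyl chelates, which lets the two ring B oxygens be told apart earlier. Nothing is gained in skeleton, but every earlier compound becomes robust. The forward step must cleave eight ethers without irreversible ionisation of O1–C2 and O7–C6.

**30 ⇒ 28 (through 29).** The bond cut is Cβ–C(ortho) of ring C. It is the only bond of the seven-membered ring whose cleavage leaves a nucleophilic arene position (ortho/para to two methoxy groups) facing a cation stabilised by the ortho/para donors of ring E. The cut removes one ring and the fifth stereocentre and restores C2 symmetry, so either of two homotopic rings may close. The forward step needs protonation at Cα only, seven-membered closure, and facial control at Cβ from the substrate.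

**28 ⇒ 25 + 27.** The Cα=Cβ double bond is cut. This detaches ring E as a simple benzyl unit and leaves the core with a one-carbon handle on C4. The olefination must work on an aldehyde flanked by two ortho branches without base damage at C3–H and C5–H; alkene geometry does not matter, because 29 erases it.

**27 ⇒ 26.** The C–P bond is cut, leading back to a commercial benzylic alcohol. The forward step must avoid the unstable benzylic halide.

**25 ⇒ 24 ⇒ 23.** No skeletal bond is cut; the oxidation level of Cα and one O–Si bond are adjusted. Cα is carried as a silyl-protected hydroxymethyl group for two reasons. An aldehyde or acetal between two ionisable carbinols would close to cyclic isobenzofuran-type acetals under the acid needed to make 10. A free aldehyde would also compete for the ylide. The price is two late functional-group steps.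

**23 ⇒ 10 + two 16.** Four bonds are cut: C3–C2, O1–C2, C5–C6 and O7–C6. This removes both heterocycles and four stereocentres at once and leaves an achiral, symmetric core plus one chiral reagent. The forward step requires two consecutive quinone methide formations, trans ring closure, and the same absolute sense on both flanks.

**16 ⇒ 14 + 15; 14 ⇒ 12 ⇒ 11.** The S–CH2 bond is cut, then the two ring C–S bonds of the thiolane. The C2-symmetric thiolane makes sulfur non-stereogenic in 16. Both C–S bonds must form with clean inversion.

**10 ⇒ 9 ⇒ 8.** The two C–S bonds to the sulfonyl groups are cut, then the two carbinol C–H bonds. The sulfinate is a leaving group that a phenoxide can expel under base; it is put on through the cations that O1 and O7 stabilise. The forward steps must ionise the carbinols without letting the Cα substituent interfere. 9 is the bis(2-hydroxybenzhydrol) precursor of the annulation.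

**8 ⇒ 7.** The two ring B O–CH3 bonds are cut (restored in the backward sense). Only these ethers are ortho to a ketone, so chelation singles them out among six.

**7 ⇒ 3 + two 5.** The two ring B–C(=O) bonds are cut. The bromine atoms of 3 fix the positions beyond doubt, and the amide delivers the ketone level directly. The forward step needs two successive bromine–lithium exchanges in one flask and one equivalent of 5 for each of them.

**3 ⇒ 2 ⇒ 1 and 5 ⇒ 4.** The O–Si and two C–Br bonds, and the amide C–N bond, are cut. Bromination must go to the two positions ortho to the CH2OH group, not between the methoxy groups.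

## Other disconnections considered

Alternative 1: The cut removes the ring B–Cα and ring B–C5 bonds, so that the seven-membered ring is assembled on a simple iodoresorcinol. In the forward step, aryl iodide A1 and primary bromide A2 (which already holds Cβ, ring E, ring C and a 4-methoxystyryl arm) would react under Pd(OAc)2, tri(2-furyl)phosphine, norbornene and Cs2CO3. The iodide is ortho-alkylated by the bromide and its ipso carbon then adds to the stilbene in a Heck closure, giving A3.
- In its favour: two C–C bonds to ring B and the carbocycle form in one catalytic operation. Cβ arrives already configured in A2; on this point it is better than the chosen plan, which relies on substrate control in a cation closure. It uses a catalytic metal where the chosen plan uses two equivalents of a chiral sulfonium salt, which is also a point in its favour.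
- Against it: A2 is a β-branched primary bromide with a β-hydrogen on a diarylmethine carbon, so slow alkylation of the palladacycle and β-hydride elimination are to be expected. A Heck closure of a seven-membered ring onto a 1,2-diaryl alkene is demanding. A3 contains neither furan: the exocyclic alkene must still be turned into the C5/C6 ring, and the C2/C3 ring must be built on a remaining ring B C–H by separate chemistry.
- Comparison: structurally it ignores the C2 symmetry. Mechanistically it is catalytic, but it postpones four of the five stereocentres. In step economy it should be clearly longer after its key step than the six operations that follow step 11 here.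

Alternative 2: The cut is the C4a–C5 bond, formed across a ten-membered ring with loss of water. In the forward step the macrocyclic aryloxy ketone A4 would be treated with CH3SO3H; the inward ring B carbon attacks the carbonyl carbon and dehydration gives the benzofuran A5.
- In its favour: the seven-membered ring and a furan ring form together, which equals the chosen plan in rings per step. Cyclodehydration of aryloxy ketones to 3-arylbenzofurans is dependable, and the macrocycle enforces the regiochemistry. Cβ and the C2/C3 ring are fixed beforehand, which is better on the Cβ question.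
- Against it: the ten-membered oxa-metacyclophane A4 needs a medium-ring closure. Strong acid threatens O1–C2 and Cβ. The new ring emerges aromatic, so C5 and C6 must be set by a late reduction of a tetrasubstituted 2,3-diarylbenzofuran; hydrogenation of such rings is difficult and cis-selective, and ionic reduction offers no absolute control.
- Comparison: structurally it is linear and makes no use of symmetry. Mechanistically it trades ylide chemistry for robust electrophilic substitution but leaves two stereocentres to an uncertain step. In step economy the route to A4 is long.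

Alternative 3: The cut removes both the ring B–C3 and the ring B–C5 bond, each made by a [3,3] shift from O1 or O7. In the forward step the bis[(R)-allylic] ether A6 would be heated in N,N-diethylaniline and should give A7 by two aromatic Claisen rearrangements.
- In its favour: it is two-directional and uses the same C2 symmetry, equal to the chosen plan. C3 and C5 arise by chirality transfer through a chair transition state, whose sense can be predicted from first principles; this is better than the analogy on which the ylide face rests. The key step needs no stoichiometric chiral reagent.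
- Against it: no ring is closed and C2 and C6 remain unset. Each propenyl group must be cleaved to a ketone (C3 and C5 then lie next to a carbonyl and can epimerise), reduced, cyclised, and the bromine removed. Aryl-substituted allyl ethers tend to ionise on heating, which costs chirality transfer. The migration termini flank the acetal-bearing carbon. The required alkene has its two aryl groups cis.
- Comparison: structurally it uses the same symmetry but forms two bonds and no ring where the chosen step forms four bonds and two rings. Mechanistically it is pericyclic and predictable against ionic chemistry that needs reagent control. In step economy it needs at least six more operations to reach the stage of 23.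

Key step: step 11

Assumption (a): the ylide of 16 is taken to react with a quinone methide through the same face of its carbon as in benzylidene transfer from this thiolane to aldehydes, which leads to (S,S)-diaryloxiranes; with the changed CIP ranking at the new carbon this corresponds to R at C2 and C6. If the salt proves mismatched, its antipode is made from (2R,5R)-hexane-2,5-diol.

Assumption (b): the configuration needed at Cβ (ring E cis to H-5) is taken to be the one favoured in the cationic closure of step 16.

## Steps

Step 1
Reactants: 1 (3,5-dimethoxyphenyl)methanol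
Product: 2 (2,6-dibromo-3,5-dimethoxyphenyl)methanol
Conditions: NBS (2.05 equiv), MeCN, 0 °C → rt, dark
Reagents that add atoms: N-bromosuccinimide, O=C1CCC(=O)N1Br
Why: Electrophilic aromatic bromination; each bromine should enter para to one methoxy group and ortho to the other (C2 and C6), the position between the two methoxy groups being the most hindered; no stereocentre is formed.

Step 2
Reactants: 2 (2,6-dibromo-3,5-dimethoxyphenyl)methanol
Product: 3 [(2,6-dibromo-3,5-dimethoxybenzyl)oxy]triisopropylsilane
Conditions: TIPSCl, imidazole, DMF, rt
Reagents that add atoms: triisopropylsilyl chloride, CC(C)[Si](Cl)(C(C)C)C(C)C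
Why: Silylation of a primary alcohol; the bulky silyl ether should resist organolithium, BCl3 at low temperature, sulfinic acid and carbonate, migrates slowly from oxygen to an ortho carbanion, and its oxygen is a poor neighbouring group for the cations of step 7.

Step 3
Reactants: 4 3,5-dimethoxybenzoyl chloride
Product: 5 N,3,5-trimethoxy-N-methylbenzamide
Conditions: MeNHOMe·HCl, pyridine, CH2Cl2, 0 °C → rt
Reagents that add atoms: N,O-dimethylhydroxylamine hydrochloride, CNOC.Cl
Why: Acylation of the hydroxylamine nitrogen by the acid chloride (Weinreb amide formation); the amide lets an aryllithium stop at the ketone level.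

Step 4
Reactants: 3 [(2,6-dibromo-3,5-dimethoxybenzyl)oxy]triisopropylsilane; 5 N,3,5-trimethoxy-N-methylbenzamide (first equivalent)
Product: 7 [4,6-dimethoxy-2-{[(triisopropylsilyl)oxy]methyl}-1,3-phenylene]bis[(3,5-dimethoxyphenyl)methanone], via mono-adduct lithium alkoxide 6 (not isolated)
Conditions: n-BuLi (1.05 equiv), THF, −78 °C; 5 (1.05 equiv); n-BuLi (1.1 equiv), −78 °C; 5 (1.3 equiv), −78 → −20 °C; aq. NH4Cl
Reagents that add atoms: second equivalent of Weinreb amide 5, COc1cc(OC)cc(C(=O)N(C)OC)c1
Why: Bromine–lithium exchange is faster than any other reaction of n-BuLi with 3 and stops at the mono-lithio stage, and the aryllithium adds to 5 to give the chelated tetrahedral adduct 6, which neither collapses nor is attacked by n-BuLi at low temperature. The second bromine can therefore be exchanged in the same flask and the new aryllithium acylated by a second equivalent of 5 (Weinreb ketone synthesis, carried out twice), so that each ring B–carbonyl bond comes from one molecule of 5 and both ketones are released only on aqueous work-up. The low temperature keeps the ortho silyloxymethyl group from passing silicon to the carbanion, and no stereocentre is formed.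

Step 5
Reactants: 7 [4,6-dimethoxy-2-{[(triisopropylsilyl)oxy]methyl}-1,3-phenylene]bis[(3,5-dimethoxyphenyl)methanone]
Product: 8 [4,6-dihydroxy-2-{[(triisopropylsilyl)oxy]methyl}-1,3-phenylene]bis[(3,5-dimethoxyphenyl)methanone]
Conditions: BCl3 (3 equiv), CH2Cl2, −78 → 0 °C; aq. NaHCO3
Reagents that add atoms: none
Why: Chelation-directed demethylation; BCl3 bridges each ketone oxygen and the ortho methoxy oxygen of ring B and chloride removes only those two methyl groups, while the four methoxy groups meta to the carbonyls and the hindered silyl ether on an electron-poor benzylic carbon should remain.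

Step 6
Reactants: 8 [4,6-dihydroxy-2-{[(triisopropylsilyl)oxy]methyl}-1,3-phenylene]bis[(3,5-dimethoxyphenyl)methanone]
Product: 9 4,6-bis[(3,5-dimethoxyphenyl)(hydroxy)methyl]-5-{[(triisopropylsilyl)oxy]methyl}benzene-1,3-diol (mixture of diastereomers)
Conditions: NaBH4, THF–MeOH, 0 °C → rt; aq. NH4Cl
Reagents that add atoms: none
Why: Hydride reduction of the two diaryl ketones; the two carbinol centres form without control, which is of no consequence because both become trigonal in step 11; the low temperature and a near-neutral work-up avoid ionisation of the doubly activated carbinols.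

Step 7
Reactants: 9 4,6-bis[(3,5-dimethoxyphenyl)(hydroxy)methyl]-5-{[(triisopropylsilyl)oxy]methyl}benzene-1,3-diol
Product: 10 4,6-bis[(3,5-dimethoxyphenyl)(4-methylbenzenesulfonyl)methyl]-5-{[(triisopropylsilyl)oxy]methyl}benzene-1,3-diol (mixture of diastereomers)
Conditions: p-TolSO2H (3 equiv), MgSO4, CH2Cl2, rt
Reagents that add atoms: 4-methylbenzenesulfinic acid, Cc1ccc(S(=O)O)cc1
Why: The ortho and para oxygens of ring B let each carbinol ionise under the weak acid and sulfinate captures the cation at sulfur (SN1 substitution, the usual way to 2-(sulfonylmethyl)phenols); the silyl ether on Cα offers no oxygen able to intercept the cation, which an acetal at this carbon would.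

Step 8
Reactants: 11 (2S,5S)-hexane-2,5-diol
Product: 12 (2S,5S)-hexane-2,5-diyl dimethanesulfonate
Conditions: MsCl, Et3N, CH2Cl2, 0 °C
Reagents that add atoms: methanesulfonyl chloride, CS(=O)(=O)Cl
Why: O-Sulfonylation; no bond to either stereocentre is touched, so both keep their configuration.

Step 9
Reactants: 12 (2S,5S)-hexane-2,5-diyl dimethanesulfonate
Product: 14 (2R,5R)-2,5-dimethylthiolane, via mesylate thiolate 13 (not isolated)
Conditions: Na2S·9H2O, EtOH, rt → 40 °C
Reagents that add atoms: sodium sulfide (as nonahydrate), [Na+].[Na+].[S-2]
Why: Two SN2 displacements by sulfur, the second intramolecular (5-exo-tet), each with inversion, so the (S,S) diol series should give the (R,R) thiolane.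

Step 10
Reactants: 14 (2R,5R)-2,5-dimethylthiolane; 15 4-methoxybenzyl bromide
Product: 16 (2R,5R)-1-(4-methoxybenzyl)-2,5-dimethylthiolan-1-ium tetrafluoroborate
Conditions: AgBF4, CH2Cl2, rt, dark
Reagents that add atoms: silver tetrafluoroborate, [Ag+].F[B-](F)(F)F
Why: S-Alkylation driven by precipitation of AgBr, which also installs a non-nucleophilic counter-ion; sulfur is not stereogenic because the trans-dimethylthiolane is C2-symmetric.

Step 11
Reactants: 10 4,6-bis[(3,5-dimethoxyphenyl)(4-methylbenzenesulfonyl)methyl]-5-{[(triisopropylsilyl)oxy]methyl}benzene-1,3-diol; 16 (2R,5R)-1-(4-methoxybenzyl)-2,5-dimethylthiolan-1-ium tetrafluoroborate (2.6 equiv, one equivalent being taken up on each flank)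
Product: 23 {[(2R,3R,5R,6R)-3,5-bis(3,5-dimethoxyphenyl)-2,6-bis(4-methoxyphenyl)-2,3,5,6-tetrahydrobenzo[1,2-b:5,4-b']difuran-4-yl]methoxy}triisopropylsilane, via sulfonium ylide 17 (not isolated), via first quinone methide 18 (not isolated), via first betaine 19 (not isolated), via mono-annulated sulfone 20 (not isolated), via second quinone methide 21 (not isolated), via second betaine 22 (not isolated)
Conditions: Cs2CO3 (6 equiv), CH2Cl2, 0 °C → rt
Reagents that add atoms: none
Why: Cs2CO3 ionises the phenols of 10 and deprotonates 16 to ylide 17; the phenoxide at O1 expels the ortho benzylic sulfinate to give quinone methide 18 (the two quinone methides cannot coexist because O1 and O7 are meta), 17 adds through carbon to the exocyclic methide carbon in a 1,4-addition that rearomatises ring B (betaine 19), the phenoxide displaces the thiolane from the new carbon with inversion (20), and the same three events on the O7 flank (21, 22) close the second ring. The closest known reaction type is the formal [4+1] annulation of o-quinone methides, released by base from 2-(sulfonylmethyl)phenols, with sulfonium ylides to trans-2,3-dihydrobenzofurans, including ylides of chiral sulfides; here it is used on both flanks of one arene. Both rings close by 5-exo-tet substitution of oxygen at the sulfonium-bearing carbon. C2 and C6 are under reagent control: the methyl groups of the C2-symmetric thiolane leave one face of the ylide carbon open, and after the inversion of the ring closure this should give R at both. C3 and C5 follow from C2 and C6, because betaine formation is reversible and the anti betaine, in which the two aryl groups avoid each other during closure, cyclises faster, so each ring should be trans. The step needs C-alkylation of the quinone methide in preference to O-benzylation of the phenoxides, trans closure and the same absolute sense twice. The substrate secures the last point because its two flanks are homotopic and react independently: an occasional event of the wrong sense should end mainly in the separable meso isomer and so enrich the C2-symmetric product statistically. The silyl ether and the methyl ethers are inert to carbonate.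

Step 12
Reactants: 23 {[(2R,3R,5R,6R)-3,5-bis(3,5-dimethoxyphenyl)-2,6-bis(4-methoxyphenyl)-2,3,5,6-tetrahydrobenzo[1,2-b:5,4-b']difuran-4-yl]methoxy}triisopropylsilane
Product: 24 [(2R,3R,5R,6R)-3,5-bis(3,5-dimethoxyphenyl)-2,6-bis(4-methoxyphenyl)-2,3,5,6-tetrahydrobenzo[1,2-b:5,4-b']difuran-4-yl]methanol
Conditions: TBAF, THF, 0 °C → rt
Reagents that add atoms: none
Why: Fluoride-induced cleavage of the Si–O bond; none of the four stereocentres is acidic enough to be affected.

Step 13
Reactants: 24 [(2R,3R,5R,6R)-3,5-bis(3,5-dimethoxyphenyl)-2,6-bis(4-methoxyphenyl)-2,3,5,6-tetrahydrobenzo[1,2-b:5,4-b']difuran-4-yl]methanol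
Product: 25 (2R,3R,5R,6R)-3,5-bis(3,5-dimethoxyphenyl)-2,6-bis(4-methoxyphenyl)-2,3,5,6-tetrahydrobenzo[1,2-b:5,4-b']difuran-4-carbaldehyde
Conditions: Dess–Martin periodinane, NaHCO3, CH2Cl2, 0 °C → rt
Reagents that add atoms: none
Why: Buffered Dess–Martin oxidation of a primary benzylic alcohol; the conditions are neutral, so the benzylic ethers should not ionise and no centre lies alpha to the new carbonyl.

Step 14
Reactants: 26 (2,4-dimethoxyphenyl)methanol
Product: 27 diethyl (2,4-dimethoxybenzyl)phosphonate
Conditions: P(OEt)3, ZnI2, toluene, reflux
Reagents that add atoms: triethyl phosphite, CCOP(OCC)OCC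
Why: ZnI2-mediated conversion of an electron-rich benzylic alcohol into its phosphonate (Michaelis–Arbuzov type C–P bond formation), which avoids the unstable 2,4-dimethoxybenzyl halide.

Step 15
Reactants: 25 (2R,3R,5R,6R)-3,5-bis(3,5-dimethoxyphenyl)-2,6-bis(4-methoxyphenyl)-2,3,5,6-tetrahydrobenzo[1,2-b:5,4-b']difuran-4-carbaldehyde; 27 diethyl (2,4-dimethoxybenzyl)phosphonate
Product: 28 (2R,3R,5R,6R)-4-[(E)-2-(2,4-dimethoxyphenyl)ethenyl]-3,5-bis(3,5-dimethoxyphenyl)-2,6-bis(4-methoxyphenyl)-2,3,5,6-tetrahydrobenzo[1,2-b:5,4-b']difuran
Conditions: 27, KOt-Bu, THF, 0 °C; then 25, −20 °C → rt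
Reagents that add atoms: none
Why: Horner–Wadsworth–Emmons olefination, expected to be E-selective; the phosphonate is deprotonated first so that no free base meets C3–H and C5–H, and the alkene geometry is in any case erased in step 16.

Step 16
Reactants: 28 (2R,3R,5R,6R)-4-[(E)-2-(2,4-dimethoxyphenyl)ethenyl]-3,5-bis(3,5-dimethoxyphenyl)-2,6-bis(4-methoxyphenyl)-2,3,5,6-tetrahydrobenzo[1,2-b:5,4-b']difuran
Product: 30 octamethyl ether of the target, via benzylic cation 29 (not isolated)
Conditions: CF3CO2H, CH2Cl2, −20 → 0 °C
Reagents that add atoms: none
Why: Protonation at Cα gives cation 29 at Cβ, stabilised by the ortho and para methoxy groups of ring E (a cation at Cα would have only meta oxygens on ring B); either homotopic 3,5-dimethoxyphenyl ring then attacks through its ortho carbon and closes the seven-membered ring (intramolecular Friedel–Crafts alkylation, the known acid closure of 3-aryl-4-styryl-dihydrobenzofurans). The new centre Cβ is under substrate control: ring E should take the position cis to H-5, away from C6 and from the ortho methoxy group of ring C.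

Step 17
Reactants: 30 octamethyl ether of the target
Product: 31 CNP0154047.1
Conditions: BBr3 (20 equiv), CH2Cl2, −78 °C → rt; MeOH, H2O
Reagents that add atoms: none
Why: Lewis acid cleavage of the eight aryl methyl ethers (bromide attacks each methyl carbon of the boron-complexed ether); no alkene remains, and a benzylic ether bond that ionises reversibly should reclose to the more stable trans ring, so the five stereocentres are expected to survive.

## Compound list

1 | (3,5-dimethoxyphenyl)methanol | COc1cc(CO)cc(OC)c1 | starting material
2 | (2,6-dibromo-3,5-dimethoxyphenyl)methanol | COc1cc(OC)c(Br)c(CO)c1Br | intermediate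
3 | [(2,6-dibromo-3,5-dimethoxybenzyl)oxy]triisopropylsilane | COc1cc(OC)c(Br)c(CO[Si](C(C)C)(C(C)C)C(C)C)c1Br | intermediate
4 | 3,5-dimethoxybenzoyl chloride | COc1cc(OC)cc(C(=O)Cl)c1 | starting material
5 | N,3,5-trimethoxy-N-methylbenzamide | COc1cc(OC)cc(C(=O)N(C)OC)c1 | intermediate
6 | lithium alkoxide of the mono-adduct of lithiated 3 and 5 (one bromine left; new carbon not configured) | COc1cc(OC)c(C([O-])(N(C)OC)c2cc(OC)cc(OC)c2)c(CO[Si](C(C)C)(C(C)C)C(C)C)c1Br.[Li+] | intermediate (not isolated)
7 | [4,6-dimethoxy-2-{[(triisopropylsilyl)oxy]methyl}-1,3-phenylene]bis[(3,5-dimethoxyphenyl)methanone] | COc1cc(OC)c(C(=O)c2cc(OC)cc(OC)c2)c(CO[Si](C(C)C)(C(C)C)C(C)C)c1C(=O)c1cc(OC)cc(OC)c1 | intermediate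
8 | [4,6-dihydroxy-2-{[(triisopropylsilyl)oxy]methyl}-1,3-phenylene]bis[(3,5-dimethoxyphenyl)methanone] | Oc1cc(O)c(C(=O)c2cc(OC)cc(OC)c2)c(CO[Si](C(C)C)(C(C)C)C(C)C)c1C(=O)c1cc(OC)cc(OC)c1 | intermediate
9 | 4,6-bis[(3,5-dimethoxyphenyl)(hydroxy)methyl]-5-{[(triisopropylsilyl)oxy]methyl}benzene-1,3-diol (carbinol centres not controlled, mixture) | Oc1cc(O)c(C(O)c2cc(OC)cc(OC)c2)c(CO[Si](C(C)C)(C(C)C)C(C)C)c1C(O)c1cc(OC)cc(OC)c1 | intermediate
10 | 4,6-bis[(3,5-dimethoxyphenyl)(4-methylbenzenesulfonyl)methyl]-5-{[(triisopropylsilyl)oxy]methyl}benzene-1,3-diol (sulfonyl-bearing centres not controlled, mixture) | Cc1ccc(cc1)S(=O)(=O)C(c1cc(OC)cc(OC)c1)c1c(O)cc(O)c(C(c2cc(OC)cc(OC)c2)S(=O)(=O)c2ccc(C)cc2)c1CO[Si](C(C)C)(C(C)C)C(C)C | intermediate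
11 | (2S,5S)-hexane-2,5-diol | C[C@H](O)CC[C@H](C)O | starting material
12 | (2S,5S)-hexane-2,5-diyl dimethanesulfonate | C[C@H](OS(C)(=O)=O)CC[C@H](C)OS(C)(=O)=O | intermediate
13 | sodium (2R,5S)-5-[(methanesulfonyl)oxy]hexane-2-thiolate | C[C@@H]([S-])CC[C@H](C)OS(C)(=O)=O.[Na+] | intermediate (not isolated)
14 | (2R,5R)-2,5-dimethylthiolane | C[C@@H]1CC[C@@H](C)S1 | intermediate
15 | 4-methoxybenzyl bromide | COc1ccc(CBr)cc1 | starting material
16 | (2R,5R)-1-(4-methoxybenzyl)-2,5-dimethylthiolan-1-ium tetrafluoroborate | C[C@@H]1CC[C@@H](C)[S+]1Cc1ccc(OC)cc1.F[B-](F)(F)F | intermediate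
17 | (2R,5R)-2,5-dimethylthiolanium (4-methoxyphenyl)methanide (ylide of 16) | C[C@@H]1CC[C@@H](C)[S+]1[CH-]c1ccc(OC)cc1 | intermediate (not isolated)
18 | first o-quinone methide: 6-(3,5-dimethoxybenzylidene)cyclohexa-2,4-dienone of ring B with 3-hydroxy (ionised under the conditions), 4-[(3,5-dimethoxyphenyl)(tosyl)methyl] and 5-(silyloxymethyl) groups; alkene geometry not defined | O=C1C=C(O)C(C(c2cc(OC)cc(OC)c2)S(=O)(=O)c2ccc(C)cc2)=C(CO[Si](C(C)C)(C(C)C)C(C)C)C1=Cc1cc(OC)cc(OC)c1 | intermediate (not isolated)
19 | first betaine: ring B phenoxide with the 1-(3,5-dimethoxyphenyl)-2-(4-methoxyphenyl)-2-(thiolanio)ethyl group on the O1 flank, anti arrangement leading to the trans ring | COc1ccc(cc1)[C@H]([C@H](c1cc(OC)cc(OC)c1)c1c([O-])cc(O)c(C(c2cc(OC)cc(OC)c2)S(=O)(=O)c2ccc(C)cc2)c1CO[Si](C(C)C)(C(C)C)C(C)C)[S+]1[C@H](C)CC[C@H]1C | intermediate (not isolated)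
20 | mono-annulated sulfone: (2R,3R)-2,3-dihydrobenzofuran-6-ol with 2-(4-methoxyphenyl), 3-(3,5-dimethoxyphenyl), 4-(silyloxymethyl) and 5-[(3,5-dimethoxyphenyl)(tosyl)methyl] groups | COc1ccc(cc1)[C@@H]1Oc2cc(O)c(C(c3cc(OC)cc(OC)c3)S(=O)(=O)c3ccc(C)cc3)c(CO[Si](C(C)C)(C(C)C)C(C)C)c2[C@H]1c1cc(OC)cc(OC)c1 | intermediate (not isolated)
21 | second o-quinone methide: (2R,3R)-5-(3,5-dimethoxybenzylidene)-2,3-dihydrobenzofuran-6(5H)-one derived from 20; alkene geometry not defined | COc1ccc(cc1)[C@@H]1OC2=CC(=O)C(=Cc3cc(OC)cc(OC)c3)C(CO[Si](C(C)C)(C(C)C)C(C)C)=C2[C@H]1c1cc(OC)cc(OC)c1 | intermediate (not isolated)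
22 | second betaine: phenoxide of the (2R,3R)-dihydrobenzofuran with the 1-(3,5-dimethoxyphenyl)-2-(4-methoxyphenyl)-2-(thiolanio)ethyl group at C5, anti arrangement | COc1ccc(cc1)[C@@H]1Oc2cc([O-])c([C@@H](c3cc(OC)cc(OC)c3)[C@@H](c3ccc(OC)cc3)[S+]3[C@H](C)CC[C@H]3C)c(CO[Si](C(C)C)(C(C)C)C(C)C)c2[C@H]1c1cc(OC)cc(OC)c1 | intermediate (not isolated)
23 | {[(2R,3R,5R,6R)-3,5-bis(3,5-dimethoxyphenyl)-2,6-bis(4-methoxyphenyl)-2,3,5,6-tetrahydrobenzo[1,2-b:5,4-b']difuran-4-yl]methoxy}triisopropylsilane | COc1ccc([C@@H]2Oc3cc4c(c(CO[Si](C(C)C)(C(C)C)C(C)C)c3[C@H]2c2cc(OC)cc(OC)c2)[C@@H](c2cc(OC)cc(OC)c2)[C@H](c2ccc(OC)cc2)O4)cc1 | intermediate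
24 | [(2R,3R,5R,6R)-3,5-bis(3,5-dimethoxyphenyl)-2,6-bis(4-methoxyphenyl)-2,3,5,6-tetrahydrobenzo[1,2-b:5,4-b']difuran-4-yl]methanol | COc1ccc([C@@H]2Oc3cc4c(c(CO)c3[C@H]2c2cc(OC)cc(OC)c2)[C@@H](c2cc(OC)cc(OC)c2)[C@H](c2ccc(OC)cc2)O4)cc1 | intermediate
25 | (2R,3R,5R,6R)-3,5-bis(3,5-dimethoxyphenyl)-2,6-bis(4-methoxyphenyl)-2,3,5,6-tetrahydrobenzo[1,2-b:5,4-b']difuran-4-carbaldehyde | COc1ccc([C@@H]2Oc3cc4c(c(C=O)c3[C@H]2c2cc(OC)cc(OC)c2)[C@@H](c2cc(OC)cc(OC)c2)[C@H](c2ccc(OC)cc2)O4)cc1 | intermediate
26 | (2,4-dimethoxyphenyl)methanol | COc1ccc(CO)c(OC)c1 | starting material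
27 | diethyl (2,4-dimethoxybenzyl)phosphonate | CCOP(=O)(Cc1ccc(OC)cc1OC)OCC | intermediate
28 | (2R,3R,5R,6R)-4-[(E)-2-(2,4-dimethoxyphenyl)ethenyl]-3,5-bis(3,5-dimethoxyphenyl)-2,6-bis(4-methoxyphenyl)-2,3,5,6-tetrahydrobenzo[1,2-b:5,4-b']difuran | COc1ccc([C@@H]2Oc3cc4c(c(/C=C/c5ccc(OC)cc5OC)c3[C@H]2c2cc(OC)cc(OC)c2)[C@@H](c2cc(OC)cc(OC)c2)[C@H](c2ccc(OC)cc2)O4)cc1 | intermediate
29 | 1-(2,4-dimethoxyphenyl)-2-(benzodifuran-4-yl)ethyl cation from protonation of 28 at Cα, as trifluoroacetate ion pair | COc1ccc([C@@H]2Oc3cc4c(c(C[CH+]c5ccc(OC)cc5OC)c3[C@H]2c2cc(OC)cc(OC)c2)[C@@H](c2cc(OC)cc(OC)c2)[C@H](c2ccc(OC)cc2)O4)cc1.[O-]C(=O)C(F)(F)F | intermediate (not isolated)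
30 | octamethyl ether of the target (all five stereocentres R; seven-membered ring closed) | COc1ccc([C@@H]2Oc3cc4c5c(c3[C@H]2c2cc(OC)cc(OC)c2)C[C@H](c2ccc(OC)cc2OC)c2c(OC)cc(OC)cc2[C@H]5[C@H](c2ccc(OC)cc2)O4)cc1 | intermediate
31 | CNP0154047.1 (octaphenol, all five stereocentres R) | Oc1ccc([C@@H]2Oc3cc4c5c(c3[C@H]2c2cc(O)cc(O)c2)C[C@H](c2ccc(O)cc2O)c2c(O)cc(O)cc2[C@H]5[C@H](c2ccc(O)cc2)O4)cc1 | target

## Step count and least certain steps

Total: 17 steps. Longest linear sequence: 12 steps (steps 1, 2, 4, 5, 6, 7, 11, 12, 13, 15, 16, 17, from 1).

**Step 11 (key step).** The first annulation has to run on a quinone methide whose second phenol is ionised. This vinylogous carboxylate character lowers the electrophilicity of the methide carbon, so ylide addition becomes slow and more reversible. O-Benzylation of the phenoxides by 16 and decay of the ylide then gain ground, and facial and trans selectivity may erode. The fallback sets out from 10 and unveils the phenoxides one at a time. Both phenols of 10 are silylated (TBSOTf, 2,6-lutidine, CH2Cl2, −78 °C) to give the bis(tert-butyldimethylsilyl) ether of 10, F1. F1 is then treated with 16, Cs2CO3 and sparingly soluble CsF in MeCN. Each desilylation releases one phenoxide, which expels sulfinate and gives a neutral, silyloxy-substituted quinone methide that is annulated before the second silyl group is lost (fluoride-triggered quinone methide release is known chemistry). The route is rejoined at 23.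

**Step 16.** Poor facial selectivity at Cβ is the main concern, since the configuration rests only on the conformational preference of the cyclising cation; ionisation of O1–C2 or O7–C6 during a slow seven-membered closure is a second one. The fallback sets out from 28 and sets Cβ by hydrogenation. N-Bromosuccinimide in CH2Cl2 at −78 °C should induce the same ring closure through a bromonium ion and give the Cα-bromide F2 (Cα and Cβ of no consequence). DBU in toluene removes HBr to give the ring alkene F3 (Cα=Cβ). Hydrogenation of F3 over palladium on carbon (Pd/C) delivers hydrogen from the less hindered face. If that face is the wrong one, the same alkene is reduced under catalyst control with [Ir(cod)(tBu-PHOX)][B(C6H3(CF3)2)4], the ligand enantiomer being chosen for the required face. The route is rejoined at 30.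

**Step 7.** The doubly activated carbinols ionise very easily. Loss of the neighbouring silyl group with ether formation, or intermolecular Friedel–Crafts alkylation of the dimethoxyphenyl rings, may compete with capture by sulfinate. The fallback sets out from 9 and avoids acid altogether. Phenol-selective silylation (TBSCl, imidazole, DMF) gives the bis(aryl silyl ether) F4. Acetylation of the two carbinols (Ac2O, DMAP, Et3N) gives the bis(benzhydryl acetate) F5. F5 is then submitted to the fluoride-triggered twofold annulation with 16 (CsF, Cs2CO3, MeCN), in which each unveiled phenoxide expels acetate. The route is rejoined at 23.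

**Step 17.** Lewis acid ionisation of the benzylic ether bonds O1–C2 and O7–C6 may lead to capture of the resulting cations by neighbouring arenes, and cleavage of eight ethers may stop short. The fallback sets out from 30 and changes the mechanism: NaSEt in DMF at 140 °C removes the methyl groups by SN2 attack of thiolate under basic conditions, in which the benzylic ethers cannot ionise. It arrives directly at 31 and makes no new compound.

**Step 4.** The second acylation may remain incomplete. The second aryllithium is flanked by a methoxy and a silyloxymethyl group and faces the bulky first adduct, so protonation on work-up or silyl migration from oxygen to carbon may precede attack on the amide. The fallback sets out from 3 and forms the two ring B–carbon bonds by addition to 3,5-dimethoxybenzaldehyde, a far more reactive electrophile, in two exchange–addition cycles (n-BuLi, THF, −78 °C). This gives the diol F6 (mixture of diastereomers), whose two carbinols are then oxidised with Dess–Martin periodinane. The route is rejoined at 7.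

## Further compounds

F1 | step 11 | bis(tert-butyldimethylsilyl) ether of 10 | Cc1ccc(cc1)S(=O)(=O)C(c1cc(OC)cc(OC)c1)c1c(O[Si](C)(C)C(C)(C)C)cc(O[Si](C)(C)C(C)(C)C)c(C(c2cc(OC)cc(OC)c2)S(=O)(=O)c2ccc(C)cc2)c1CO[Si](C(C)C)(C(C)C)C(C)C
F2 | step 16 | Cα-bromo derivative of 30 from bromonium-induced ring closure (Cα and Cβ not defined) | COc1ccc([C@@H]2Oc3cc4c5c(c3[C@H]2c2cc(OC)cc(OC)c2)C(Br)C(c2ccc(OC)cc2OC)c2c(OC)cc(OC)cc2[C@H]5[C@H](c2ccc(OC)cc2)O4)cc1
F3 | step 16 | Cα=Cβ dehydro derivative of 30 (ring alkene) | COc1ccc([C@@H]2Oc3cc4c5c(c3[C@H]2c2cc(OC)cc(OC)c2)C=C(c2ccc(OC)cc2OC)c2c(OC)cc(OC)cc2[C@H]5[C@H](c2ccc(OC)cc2)O4)cc1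
F4 | step 7 | bis(aryl tert-butyldimethylsilyl ether) of 9 (carbinol centres not controlled) | CC(C)(C)[Si](C)(C)Oc1cc(O[Si](C)(C)C(C)(C)C)c(C(O)c2cc(OC)cc(OC)c2)c(CO[Si](C(C)C)(C(C)C)C(C)C)c1C(O)c1cc(OC)cc(OC)c1
F5 | step 7 | bis(benzhydryl acetate) of F4 | CC(=O)OC(c1cc(OC)cc(OC)c1)c1c(O[Si](C)(C)C(C)(C)C)cc(O[Si](C)(C)C(C)(C)C)c(C(OC(C)=O)c2cc(OC)cc(OC)c2)c1CO[Si](C(C)C)(C(C)C)C(C)C
F0 | step 17 | none | none
F6 | step 4 | [4,6-dimethoxy-2-{[(triisopropylsilyl)oxy]methyl}-1,3-phenylene]bis[(3,5-dimethoxyphenyl)methanol] (carbinol centres not controlled) | COc1cc(OC)c(C(O)c2cc(OC)cc(OC)c2)c(CO[Si](C(C)C)(C(C)C)C(C)C)c1C(O)c1cc(OC)cc(OC)c1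
A1 | alternative 1 | 1-iodo-2,4-bis(methoxymethoxy)benzene | COCOc1ccc(I)c(OCOC)c1
A2 | alternative 1 | 2-[(1R)-2-bromo-1-(2,4-dimethoxyphenyl)ethyl]-1,5-dimethoxy-3-[(E)-2-(4-methoxyphenyl)ethenyl]benzene | BrC[C@H](c1ccc(OC)cc1OC)c1c(OC)cc(OC)cc1/C=C/c1ccc(OC)cc1
A3 | alternative 1 | dibenzocycloheptane with exocyclic 4-methoxybenzylidene group at the future C5 and bis(methoxymethoxy) ring B | COCOc1cc(OCOC)c2c(c1)C[C@H](c1ccc(OC)cc1OC)c1c(OC)cc(OC)cc1/C2=C\c1ccc(OC)cc1
A4 | alternative 2 | ten-membered aryloxy ketone (oxa-metacyclophane) carrying the C2/C3 dihydrofuran and the Cα–Cβ bridge; carbon next to the ketone not defined | COc1ccc([C@@H]2Oc3cc4cc(c3[C@H]2c2cc(OC)cc(OC)c2)C[C@H](c2ccc(OC)cc2OC)c2c(OC)cc(OC)cc2C(=O)C(c2ccc(OC)cc2)O4)cc1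
A5 | alternative 2 | benzofuran-fused dibenzocycloheptane, octamethyl ether of the 5,6-didehydro target | COc1ccc([C@@H]2Oc3cc4oc(-c5ccc(OC)cc5)c5c4c(c3[C@H]2c2cc(OC)cc(OC)c2)C[C@H](c2ccc(OC)cc2OC)c2c(OC)cc(OC)cc25)cc1
A6 | alternative 3 | 2-bromo-5-(dimethoxymethyl)-1,3-bis{[(2R,3E)-4-(3,5-dimethoxyphenyl)-3-(4-methoxyphenyl)but-3-en-2-yl]oxy}benzene | COC(OC)c1cc(O[C@H](C)/C(c2ccc(OC)cc2)=C/c2cc(OC)cc(OC)c2)c(Br)c(O[C@H](C)/C(c2ccc(OC)cc2)=C/c2cc(OC)cc(OC)c2)c1
A7 | alternative 3 | 4,6-bis(rearranged) 2-bromoresorcinol acetal with both C3-type centres set | COC(OC)c1c([C@H](/C(c2ccc(OC)cc2)=C/C)c2cc(OC)cc(OC)c2)c(O)c(Br)c(O)c1[C@H](/C(c1ccc(OC)cc1)=C/C)c1cc(OC)cc(OC)c1
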